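Compared with Monday's flask, Saturday's holds 3.00 times the substrate, and at 15 min it holds 2.62 times the target, but at 73 min just 2.11 times.

| flask | substrate | time |
|---|---|---|
| Monday's | 0.200 M |  |
| Thursday's | 0.100 M |  |
| Saturday's | 0.600 M |  |
| Sunday's | 0.500 M | 73 min |

| Monday's run: time / min | Monday's run: [target] / M | Thursday's run: time / min | Thursday's run: [target] / M | Saturday's run: time / min | Saturday's run: [target] / M |
|---|---|---|---|---|---|
| 15 | 0.0284 | 15 | 0.0153 | 15 | 0.0744 |
| 29 | 0.0456 | 29 | 0.0251 | 29 | 0.1115 |
| 44 | 0.0599 | 44 | 0.0338 | 44 | 0.1359 |
| 58 | 0.0680 | 58 | 0.0376 | 58 | 0.1472 |
| 73 | 0.0740 | 73 | 0.0408 | 73 | 0.1564 |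

(standard deviation of a reading: 6 × 10⁻⁴ M)

1. order of the initial rate in [substrate], near the charge of the Monday's run, the rate being that where two percent of its substrate are target (one fixed amount of target, the same in the runs compared)
2. target in the Sunday's run at 73 min, as a share of the substrate charged

- Overall: substrate -> target.
- Constant volume, constant temperature.
- An order is taken over about fifteen percent of the charge, up and down.

Those two ratios seem at odds. Early target keeps nearly in step with the charge, which looks first-order, and a purely first-order flask turns the same share of its charge at any charge. Yet the share at 73 min falls from 40.8 % on Thursday to 37.0 % on Monday and 26.1 % on Saturday.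

So treat the falling share as a correction, and suppose a loss beside the main route that goes with the square of the charge. Then Q, the charge over the target at that time (the reciprocal of the yield), rises on a straight line with charge. Monday and Saturday give a slope of 2.83 M⁻¹. This is b, the yield penalty, the rise of Q per molar of charge. Stepping back from Saturday's charge to Sunday's gives Q = 3.55, so my reckoning puts Sunday's yield at 28.2 %.

The forecast gives an order of 0.93, on the ground that “the earliest rates are almost proportional to charge”, and reaches 28.1 % separately, by interpolating the logarithm of the target at 73 min against the logarithm of the charge.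

The flask gives 27.9 % and an order of 1.0.

    substrate → target (0.01170 min⁻¹)
    2 substrate → side product (0.04206 M⁻¹ min⁻¹)
    substrate + target → 2 target (0.01224 M⁻¹ min⁻¹)
    target → decomposed product (0.003594 min⁻¹)

Once the same amount of target has been made, Saturday's rate is 3.1 times Monday's. Start now from Sunday's Q, 3.58, and step down to Thursday's charge with b. That gives Q = 2.45, a yield of 40.8 %, and Thursday's reading is 40.8 %.

Readings and results were generated by integration with constants of no real substance, noise included.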